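**Plan**

- Retrosynthesis: the C2 hydroxyl is traced back to a methoxyl and the quinone ring to a 1,2,4,5-tetramethoxybenzene ring; the chain (C1–C15, counted from the ring) is then cut at C7–C8, and last at the ring–C1 bond and at the C8=C9 double bond.
- Enabling feature: C7 is an unactivated primary sp3 carbon of the heptamethylene tether and C8 the terminal sp2 carbon of the 8Z,11Z skipped diene, so both can be carbon–bromine electrophiles that one nickel catalyst tells apart; the tetramethoxybenzene ring has no reducible group and masks the quinone ring during this reductive union.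
- Forward: 1,2,4,5-tetramethoxybenzene 1, n-BuLi 2 and 1,7-dibromoheptane 3 give, via aryllithium 4, bromide 5 (ring–C1 bond); (Z)-hept-3-en-1-ol 6 gives aldehyde 7 and then the Z,Z-bromodiene 8 (C8=C9 by Wittig reaction).
- Bromides 5 and 8 are joined at C7–C8 by nickel-catalysed reductive cross-electrophile coupling to arene 9; oxidation gives dimethoxyquinone 10 and one selective O-demethylation gives the target 11.
- Stereochemistry: there is no stereocentre; the 11Z alkene is bought with 6, the 8Z alkene is set in the kinetic Wittig step, and both are carried through the coupling with retention.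

Key step: step 4

Remark: the quinone ring is numbered C1–C6 with the chain at C3 (C1 and C4 carbonyls, C2–OH, C5–OMe), and (Z)-hept-3-en-1-ol is taken to be available as a commercial flavour chemical.

**Step 1**
Reactants: 1 1,2,4,5-tetramethoxybenzene; 2 n-butyllithium; 3 1,7-dibromoheptane
Product: 5 3-(7-bromoheptyl)-1,2,4,5-tetramethoxybenzene, via aryllithium 4 (not isolated)
Conditions: TMEDA, THF, 0 °C → rt; then inverse addition to 3 (3 equiv), THF–DMPU, −40 °C → rt
Reagents that add atoms: none
Why: Directed ortho-metalation of 1 at the ring position flanked by two methoxy groups (both free positions are equivalent) followed by SN2 alkylation of aryllithium 4 by the primary dibromide, with inverse addition into excess 3 to suppress double arylation.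

**Step 2**
Reactants: 6 (Z)-hept-3-en-1-ol
Product: 7 (Z)-hept-3-enal
Conditions: Dess–Martin periodinane (1.2 equiv), CH2Cl2, 0 °C → rt; filtration through silica (pentane–Et2O), solution used at once
Reagents that add atoms: none
Why: Dess–Martin oxidation of a primary alcohol under near-neutral conditions at low temperature should stop at the aldehyde and leave the Z-configured β,γ-double bond in place, the crude aldehyde being used immediately.

**Step 3**
Reactants: 7 (Z)-hept-3-enal
Product: 8 (1Z,4Z)-1-bromoocta-1,4-diene
Conditions: BrCH2PPh3Br (1.3 equiv), KOtBu (1.25 equiv), THF, −78 °C; then 7, −78 → −20 °C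
Reagents that add atoms: (bromomethyl)triphenylphosphonium bromide, BrC[P+](c1ccccc1)(c1ccccc1)c1ccccc1.[Br-]
Why: Wittig olefination with the α-bromo ylide Ph3P=CHBr under kinetic control at −78 °C (the bromo counterpart of the Stork–Zhao iodo-olefination) should give the Z-bromoalkene through the cis-oxaphosphetane, and pre-forming the ylide with a slight deficit of base protects the enolisable β,γ-unsaturated aldehyde from isomerisation.

**Step 4**
Reactants: 5 3-(7-bromoheptyl)-1,2,4,5-tetramethoxybenzene; 8 (1Z,4Z)-1-bromoocta-1,4-diene
Product: 9 1,2,4,5-tetramethoxy-3-[(8Z,11Z)-pentadeca-8,11-dien-1-yl]benzene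
Conditions: NiI2 (10 mol %), 2,2'-bipyridine (10 mol %), Mn powder (2 equiv), DMPU, 25 °C; 8 in slight excess
Reagents that add atoms: none
Why: Zerovalent nickel–bipyridine should insert into the vinylic C8–Br bond of 8 with retention to give a (Z,Z)-dienyl divalent nickel bromide, while a monovalent nickel halide abstracts bromine from the primary C7–Br bond of 5 to give the C7 radical. Capture of that radical by the dienylnickel species and reductive elimination from trivalent nickel form the C7–C8 bond, and manganese returns the nickel to the zerovalent state. The closest known reaction type is the nickel-catalysed reductive cross-electrophile coupling of alkenyl bromides with unactivated primary alkyl bromides. No ring is closed and no stereocentre is created; the 8Z geometry is controlled by the configuration of 8, because oxidative addition and reductive elimination at sp2 carbon are stereoretentive, and the 11Z alkene is a spectator. The step needs cross- over homo-coupling, which the different hybridisation of the two brominated carbons secures (two-electron path at sp2 C8, one-electron path at sp3 C7), and it needs the skipped diene to stay unconjugated, which the base-free room-temperature conditions and the fast capture of the radical by nickel should secure. The tetramethoxybenzene ring carries no reducible group, so the head is inert to manganese and to low-valent nickel.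

**Step 5**
Reactants: 9 1,2,4,5-tetramethoxy-3-[(8Z,11Z)-pentadeca-8,11-dien-1-yl]benzene
Product: 10 2,5-dimethoxy-3-[(8Z,11Z)-pentadeca-8,11-dien-1-yl]cyclohexa-2,5-diene-1,4-dione
Conditions: (NH4)2Ce(NO3)6 (2.5 equiv), MeCN–H2O, 0 °C, short reaction time
Reagents that add atoms: water, O
Why: Oxidative demethylation of a para-dimethoxyarene by (NH4)2Ce(NO3)6 through the arene radical cation and ipso attack of water; either para pair of methoxy groups leads to the same 2,5-dimethoxy-3-alkyl-1,4-benzoquinone, and the isolated Z alkenes should not be touched by the one-electron oxidant in the short time at 0 °C.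

**Step 6**
Reactants: 10 2,5-dimethoxy-3-[(8Z,11Z)-pentadeca-8,11-dien-1-yl]cyclohexa-2,5-diene-1,4-dione
Product: 11 Sorgoleone-360, 2-hydroxy-5-methoxy-3-[(8Z,11Z)-pentadeca-8,11-dien-1-yl]cyclohexa-2,5-diene-1,4-dione
Conditions: 70% aq. HClO4, 1,4-dioxane, 0 °C → rt, stopped at full conversion of 10
Reagents that add atoms: water, O
Why: Acid-catalysed hydrolysis of a vinylogous methyl ester by addition of water and loss of methanol; the C2 methoxy group, wedged between the C3 chain and the C1 carbonyl, is twisted out of conjugation and should therefore react ahead of the planar, fully conjugated C5 methoxy group, a selectivity with close precedent in 3-alkyl-2,5-dimethoxy-1,4-benzoquinones.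

**Compound list**

1 | 1,2,4,5-tetramethoxybenzene | COc1cc(OC)c(OC)cc1OC | starting material
2 | n-butyllithium | [Li]CCCC | starting material
3 | 1,7-dibromoheptane | BrCCCCCCCBr | starting material
4 | (2,3,5,6-tetramethoxyphenyl)lithium | [Li]c1c(OC)c(OC)cc(OC)c1OC | intermediate
5 | 3-(7-bromoheptyl)-1,2,4,5-tetramethoxybenzene | COc1cc(OC)c(OC)c(CCCCCCCBr)c1OC | intermediate
6 | (Z)-hept-3-en-1-ol | CCC/C=C\CCO | starting material
7 | (Z)-hept-3-enal | CCC/C=C\CC=O | intermediate
8 | (1Z,4Z)-1-bromoocta-1,4-diene | CCC/C=C\C/C=C\Br | intermediate
9 | 1,2,4,5-tetramethoxy-3-[(8Z,11Z)-pentadeca-8,11-dien-1-yl]benzene | CCC/C=C\C/C=C\CCCCCCCc1c(OC)c(OC)cc(OC)c1OC | intermediate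
10 | 2,5-dimethoxy-3-[(8Z,11Z)-pentadeca-8,11-dien-1-yl]cyclohexa-2,5-diene-1,4-dione | CCC/C=C\C/C=C\CCCCCCCC1=C(OC)C(=O)C=C(OC)C1=O | intermediate
11 | Sorgoleone-360, 2-hydroxy-5-methoxy-3-[(8Z,11Z)-pentadeca-8,11-dien-1-yl]cyclohexa-2,5-diene-1,4-dione | CCC/C=C\C/C=C\CCCCCCCC1=C(O)C(=O)C=C(OC)C1=O | target

**Step count and risks**

Total step count: 6. Longest linear sequence: 5 steps (6 → 7 → 8 → 9 → 10 → 11; steps 2, 3, 4, 5, 6).

Steps most likely to fail:

1. Step 4. What may go wrong: homocoupling of the alkenyl bromide, hydrogen-atom transfer from the doubly allylic C10 methylene to the C7 radical, or Z-to-E drift and migration of the skipped diene if a nickel hydride forms. The fallback replaces the radical cross-electrophile union by a polar cross-coupling with a preformed C7 nucleophile. It sets out from 5, which with Mg turnings in THF should give the Grignard reagent [7-(2,3,5,6-tetramethoxyphenyl)heptyl]magnesium bromide F1. F1 is then coupled with 8 under Fe(acac)3 catalysis in THF–NMP at 0 °C, a stereoretentive iron-catalysed Kumada-type alkyl–alkenyl coupling, and the route is rejoined at 9.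

2. Step 3. What may go wrong: insufficient Z selectivity in the kinetic Wittig step, or base-induced migration of the β,γ double bond of 7 into conjugation before olefination. The fallback sets the C1 geometry by a selective hydrogenolysis instead of a kinetic olefination. It sets out from 7, which under base-free dibromo-olefination (CBr4, PPh3, CH2Cl2, 0 °C; first stage of the Corey–Fuchs sequence) should give (4Z)-1,1-dibromoocta-1,4-diene F2. Hydrogenolysis of F2 with Bu3SnH and catalytic Pd(PPh3)4 should remove only the bromine trans to the chain, since that C–Br bond adds to zerovalent palladium faster, and the route is rejoined at 8.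

3. Step 6. What may go wrong: hydrolysis at the C5 methoxy group, hydrolysis of both methoxy groups, or acid-induced isomerisation of the diene if the reaction is slow. The fallback reverses the order of differentiation. It sets out from 10, which on exhaustive hydrolysis (aq. NaOH, EtOH, argon, then dilute HCl) should give 2,5-dihydroxy-3-[(8Z,11Z)-pentadeca-8,11-dien-1-yl]cyclohexa-2,5-diene-1,4-dione F3. Acid-catalysed vinylogous esterification of F3 (MeOH, catalytic H2SO4) should methylate the unhindered C5 oxygen, where the new methoxy group can lie in plane, and leave the hydroxyl next to the chain free, so the route is rejoined at 11.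

**Further compounds**

F1 | step 4 | [7-(2,3,5,6-tetramethoxyphenyl)heptyl]magnesium bromide | COc1cc(OC)c(OC)c(CCCCCCC[Mg]Br)c1OC
F2 | step 3 | (4Z)-1,1-dibromoocta-1,4-diene | CCC/C=C\CC=C(Br)Br
F3 | step 6 | 2,5-dihydroxy-3-[(8Z,11Z)-pentadeca-8,11-dien-1-yl]cyclohexa-2,5-diene-1,4-dione | CCC/C=C\C/C=C\CCCCCCCC1=C(O)C(=O)C=C(O)C1=O
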